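- My question was which set-up leaves the highest share of target among target, isomer of the product and over-reaction product.

the same everywhere: free catalyst 71 µM
- west: starting material 10 mM (fed, over 5.00 min); time 5.0 min; a stirred flask in which starting material is dosed at a steady rate over 5.00 min without added volume, worked up at 5.0 min
- east: starting material 10 mM; one stirred flow tank at steady state, fed with the mixture as stated, mean residence time 5.0 min
- north: starting material 10 mM; time 5.0 min; a closed flask charged with all of it at once and left for 5.0 min
- south-east: starting material 10 mM; one stirred flow tank at steady state, fed with the mixture as stated, mean residence time 50.0 min

    starting material ⇌ other conformer (K1 = 0.047, k1 = 0.0045 /s)
    free catalyst + other conformer → free catalyst + isomer of the product (k2 = 47 /M/s)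
    starting material + free catalyst → free catalyst + target (k3 = 40 /M/s)
    target → over-reaction product (k4 = 0.0014 /s)
    2 free catalyst → spent catalyst (k5 = 9.4 /M/s)

- a doubled species enters its step squared and goes two at a time
- the stated concentrations are those of everything mixed, before any reaction; amounts are the same in each set-up
- the feed brings no volume worth counting
- run time (west): 5.0 min

1. the set-up with the highest share of target in all that became target or isomer of the product or over-reaction product, at the outlet or at the end ("none" if the first two lie within 2 percentage points) (west / east / north / south-east / none)
2. share of target in all that became target or isomer of the product or over-reaction product, at the outlet or at the end, west
3. share of target in all that became target or isomer of the product or over-reaction product, at the outlet or at the end, east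
4. share of target in all that became target or isomer of the product or over-reaction product, at the outlet or at the end, north
5. share of target in all that became target or isomer of the product or over-reaction product, at the outlet or at the end, south-east

- I began with the balance of the reagent charged in the smaller amount, free catalyst, at 71 µM against 10 mM of starting material: both forming steps give it back and pairing removes it, so it multiplies both formation rates and drops out of their ratio.
- The other conformer returns to starting material at 0.0957 /s but, with free catalyst as charged, goes to isomer at 0.00334 /s, so it stays near 0.047 times c(starting material), a Curtin–Hammett case, and I gave target 94.8% of what forms.
- The rest depends on how long target waits, so with 0.0014 /s and 5.0 min I reckoned 0.420 for the exposure, which I defined as the rate constant of over-reaction times the mean residence time of a tank or the run time of a flask.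
- In a tank at steady state, the balance of over-reaction product makes c(over-reaction product) equal to the exposure times c(target), whatever free catalyst does, so I divided the target part by one plus the exposure and got 66.7% for east.
- For the flasks I multiplied the target part by the exponential of minus the exposure, scaled by the mean age of target as a fraction of the run time. As a rough estimate I took that age as half of the time in north, giving 76.8%, and as a third in west, where starting material builds up during dosing, giving 82.4%.
- I then turned the question round: the answer "none" needed my first two, west and north, within 2 percentage points, but mine stood 5.6 points apart, so I committed to west.
- The forecast named west, with 81.8% for west, 66.9% for east, 74.6% for north and 18.2% for south-east, on the ground that “Dosing forms target latest and so protects it best”.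
- The simulation named west, with 81.9% for west, 66.9% for east, 74.8% for north and 18.2% for south-east.
- In east, target left by outflow at 0.200 /min and over-reacted at 0.0840 /min, an exposure of 0.420, and the share stood at 66.9%. In south-east, outflow stood at 0.0200 /min, slower than over-reaction, the exposure was ten times larger at 4.20, and there the tank rule reads 18.2% and the simulation 18.2%.

Its constants are invented; the flask was simulated.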